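## Analysis of the target

The target joins a 2-methoxy-3,5-dimethyl-4H-pyran-4-one to a pentamethylated bicyclo[4.2.0]octene. Ring A (C1–C6) is bridged from C2 to C5 by a peroxide, and ring B is the cyclobutane C1–C6–C7–C8. All six stereocentres (C1, C2, C5, C6, C7, C8) are contiguous, and C1, C5 and C7 are fully substituted. The fusion is cis. The methyls on C1, C7 and C8 and the hydrogen on C6 lie on one face of ring B, while the pyranone on C7 lies on the other face, under ring A (endo) and trans to the C8 methyl. The peroxide sits on the face of ring A that is turned away from ring B.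

The O–O bond tolerates neither hydrides, enolates, transition metals nor heat, and C2 carries a hydrogen, so amine bases start a Kornblum–DeLaMare cleavage. The methoxypyranone is sensitive to ultraviolet light and aqueous acid. The diene that precedes the peroxide is acid-labile and can valence-isomerise.

The difficulty has two parts. Ring B is crowded, with a quaternary carbon carrying the heterocycle next to two further methylated carbons. One enantiomer is also needed of a skeleton whose most direct pericyclic precursors are achiral.

The strategy rests on the methyl pattern. Without the peroxide, ring A is a C2=C3–C4=C5 diene, and opening C1–C6 gives a cycloocta-1,3,5-triene in which C1, C3, C5 and C7 each bear a methyl. That is the pattern of 1,3,5,7-tetramethylcyclooctatetraene, to which only a methyl on C8 and an acyl carbon on C7 must be added.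

## Retrosynthetic reasoning

Atom numbers are those of the bicyclo[4.2.0]octane core and are kept for the monocyclic precursors.

**19 to 18.** The C2–O and C5–O bonds of 19 are cut first, in a retro-[4+2] sense, which returns the cyclohexadiene 18. The peroxide would not survive any reducing, basic or organometallic step, so it has to come last. The forward photooxygenation must reach the diene from the convex face. In 18 the concave face is closed by ring B and by the endo pyranone.

**18 to 11 and 12.** The pyranone is bonded to the quaternary C7, so coupling a finished heterocycle to the carbocycle is not realistic. The ring is better grown from a one-carbon handle on C7, and it is taken apart in four cuts: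
- the O–CH3 bond (18 back through pyrylium salt 17 to hydroxypyranone 16);
- the ring O–C(=O) bond (16 back to diketo ester 15);
- one oxidation level (15 back to aldol 14);
- the C–C bond between the carbinol carbon and the γ-carbon of keto ester 12 (14 back to aldehyde 11 and dianion 13).

Compound 12 supplies four of the five ring carbons and both ring methyls, and 11 supplies the fifth carbon. The forward sequence needs γ-selective addition to a neopentyl aldehyde and methylation at the lactone carbonyl oxygen rather than at the 4-hydroxyl.

**11 to 9.** Aldehyde 11 is traced through alcohol 10 to ester 9. Only the oxidation level changes and the acyl–oxygen bond to the auxiliary is cut. The ester is too hindered to acylate 13 directly, so the two-step detour is accepted. The gain is that the chiral alcohol part of 9 turns the two antipodal carbocycles into diastereomers, and the resolution is done there.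

**9 to 8.** The C1–C6 bond of 9 is cut in a retro-6π sense to the monocyclic triene 8. This removes ring B and two stereocentres at no cost in reagents. The forward disrotatory closure makes the fusion cis by symmetry. It must then place the ester, not the two methyls, under the diene.

**8 to 4, 5 and 6.** In 8 only two bonds distinguish the ring from a symmetrical hydrocarbon, namely C8–CH3 and C7–CO2R. Cutting both leads through anion 7 to dianion 4, methyl donor 5 and chloroformate 6. No other pair of cuts removes all remaining complexity at once, because all four other methyls are already in place. The forward step has to add two different electrophiles to neighbouring carbons, on opposite faces.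

**4 to 1.** Dianion 4 is the two-electron reduction product of 3. The eight ring carbons of 3 are two C4 units joined head to tail, each being the C3–C6 segment of pyranone 1 after decarboxylation. Heat alone offers no path to that connectivity. The union is therefore done with light (1 to 2), and the twofold decarboxylation follows as a separate thermal step (2 to 3).

## Alternatives that were turned down

**Alternative 1:** Ring B is cut at C6–C7 and C1–C8, which unravels it into an alkene and one enone double bond of ring A.

Forward key step: the achiral quinol ether A1 would be irradiated with a chiral Lewis acid. Its tethered alkene would add across one of the two enantiotopic enone units and give the tricyclic ketone A2, with ring B and a tetrahydrofuran (C5–O–CH2–C7) in place.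

In its favour:
- A1 is one dearomatising step from commercial materials.
- The three-atom tether dictates the regiochemistry.
- Four stereocentres arise in one operation.
- The absolute configuration would come from a catalyst. On this point it is clearly stronger than the chosen route, which discards material in a separation.

Against it:
- Cross-conjugated cyclohexadienones have fast photorearrangement channels of their own.
- The carbonyl that must bind the Lewis acid is flanked by two methyls.
- The addition passes through a triplet 1,4-diradical, in which rotation about C7–C8 can erase the alkene geometry and with it C8.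
- The tether forces the C5 oxygen of A2 onto the concave face, the side of the C7 CH2 group, whereas the target has its C5–O bond on the convex face.

Because of the last point, the C5–O bond and the C2 carbonyl must both be removed again (reduction, ether cleavage, 1,4-elimination) to uncover the diene. The same pyranone construction and photooxygenation would follow only after that.

Comparison: the chosen route reaches the diene at the right oxidation level with no oxygen to remove. It offers brevity in place of catalytic asymmetry.

**Alternative 2:** The C3=C4 double bond of the monocyclic triene is cut to two carbonyl groups.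

Forward key step: low-valent titanium would couple the aldehyde (C4) and the methyl ketone (C3) of the open-chain keto aldehyde A3 to the cyclooctatriene A4. A4 would close in the same pot across C1–C6 to the bicyclic silyl ether A5.

In its favour: C7 and C8 are made in an open chain by established asymmetric methods, every carbon is placed without regiochemical ambiguity, and A5 enters the same endgame. In predictability of regiochemistry and of absolute configuration it is stronger than the chosen route.

Against it:
- A3 carries a vicinal quaternary/tertiary pair and two Z-trisubstituted alkenes conjugated to carbonyl groups. Such alkenes isomerise easily, all the more next to Lewis-acidic titanium.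
- Low-valent titanium can also stop at the pinacol or reduce the enone.
- Closing an eight-membered ring by an intermolecular-type coupling is entropically costly.
- Building A3 should take well over ten steps.

Comparison: the chosen route reaches the same triene level in four steps and concentrates its uncertainty in one of them.

**Alternative 3:** The C7–C8 bond is cut in a retro-Claisen sense.

Forward key step: the cyclic allyl vinyl ether A6 would undergo a [3,3] shift in which the ring O–C5 bond breaks as C7–C8 forms. The six-membered oxacycle thus grows into the cyclooctadienone A7.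

In its favour: C7 and C8 are formed together in an ordered, bridged chair-like transition state. Their relative configuration then follows from two alkene geometries, and their absolute configuration from the single C5–O stereocentre. This is real chirality transfer and is better controlled than the chosen key step.

Against it:
- A6 needs an enantiopure tertiary, doubly allylic ether carbon that ionises easily.
- It also needs a geometrically pure and acid-labile exocyclic ethylidene enol ether and a defined trisubstituted alkene.
- The shift has to build a quaternary carbon.
- A7 lacks the C1 methyl and the C1=C2 bond. Adding them through an enol derivative raises a C2 versus C8 regiochemical question and puts the C8 stereocentre, now α to a ketone, at risk of epimerisation.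

Comparison: counting the preparation of A6 and the repair of A7, the route is much longer. The chosen route has all ring methyls in place from the start.

Key step: step 4

Numbering remark: C1 is the methylated fusion carbon, C6 the CH fusion carbon, C7 the quaternary carbon and C8 the CHCH3 carbon. This also applies to 3, 4, 7 and 8.

Assumption: 2 is formulated as the centrosymmetric trans head-to-tail [4+4] dimer. For the route only the head-to-tail connectivity (C3–C6' and C6–C3', pyranone numbering) matters, because it alone fixes the 1,3,5,7 pattern of 3.

## Route

Step 1
Reactants: 1 4,6-dimethyl-2H-pyran-2-one (two molecules)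
Product: 2 trans head-to-tail [4+4] photodimer of 1 (tetramethylcycloocta-1,5-diene core with two –O–C(=O)– bridges on opposite faces, centrosymmetric)
Conditions: hν (Pyrex-filtered medium-pressure Hg lamp), Ph2CO (cat.), benzene (concentrated), rt, Ar; crystallisation
Reagents that add atoms: none
Why: Photodimerisation of a 2-pyranone, in which two molecules stack head to tail and join C3 to C6' and C6 to C3' ([4+4] photocycloaddition, a mode known for 2-pyranones and 2-pyridones). Light is used because heating 1 alone does not give this connectivity; the four new stereocentres vanish in step 2.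

Step 2
Reactants: 2 photodimer
Product: 3 1,3,5,7-tetramethylcycloocta-1,3,5,7-tetraene
Conditions: neat, 250–300 °C, reduced pressure, product distilled out
Reagents that add atoms: none
Why: Each bridge of 2 is a 3,6-dihydro-2-pyranone, a formal hetero-Diels–Alder adduct of CO2, and extrudes CO2 by retro-[4+2] on heating; two extrusions turn the 1,5-diene core into the tetraene. The head-to-tail union puts the methyls on alternate ring carbons.

Step 3
Reactants: 3 1,3,5,7-tetramethylcyclooctatetraene
Product: 4 dipotassium 1,3,5,7-tetramethylcyclooctatetraenediide (titrated THF solution, freed from metal)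
Conditions: K (2.2 equiv), THF, −20 °C → rt, Ar; cannula filtration
Reagents that add atoms: potassium, [K]
Why: Alkali-metal reduction of a cyclooctatetraene, in which two electrons convert the tub-shaped 8π polyene into the planar aromatic 10π dianion. Excess metal is removed because it would consume 5 in the next step.

Step 4
Reactants: 4 dipotassium tetramethylcyclooctatetraenediide; 5 iodomethane; 6 (−)-menthyl chloroformate [(1R,2S,5R)-2-isopropyl-5-methylcyclohexyl carbonochloridate]
Product: 8 (−)-menthyl (1R,8R)-1,3,5,7,8-pentamethylcycloocta-2,4,6-triene-1-carboxylate (ester trans to the CH3 on the neighbouring CH carbon), via potassium pentamethylcyclooctatrienide 7 (not isolated)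
Conditions: 5 (1.0 equiv, slow addition), THF, −78 °C; then 6 (1.1 equiv), −78 → −30 °C; cold aq NH4Cl, work-up below 0 °C
Reagents that add atoms: none
Why: Proposed new method: iodomethane 5 alkylates the planar aromatic 10π dianion 4 in an SN2 step at one of its four equivalent unsubstituted ring carbons (C8–CH3 bond), which leaves the mirror-symmetric heptatrienyl anion 7 with its charge on the methylated carbons C1, C3, C5 and C7. Chloroformate 6 then acylates the terminus C7 by addition–elimination (C7–CO2R bond), so that the conjugated C1=C2–C3=C4–C5=C6 triene of 8 remains; two skeletal bonds form and no ring is closed. The closest known reaction type is the twofold alkylation or carboxylation of cyclooctatetraene dianions to 7,8-disubstituted cycloocta-1,3,5-trienes; new are the two different electrophiles, the tetramethyl substrate and the quaternary carbon that results. C8 becomes stereogenic only when C7 reacts, and the C7/C8 relation is controlled by the C8 methyl, which covers one face of the neighbouring terminus and sends 6 to the other face, so that the ester ends up trans to that methyl. The absolute sense depends on which of the two enantiotopic termini (C7 or C1) is acylated; only the remote menthyl group of 6 tells them apart, so 8 is expected together with a similar amount of the diastereomer that has the mirror-image ring, and the pair is carried to step 5. Needed are mono- before dimethylation (one equivalent of 5 added slowly to cold 4), attack at CH before C(CH3) (shielding by the ring methyls) and terminal 1,2- before internal 1,4-acylation. For the last point the substrate offers only that all four charged carbons are equally substituted and that attack at C7 alone keeps the triene conjugated; this is the open question of the route.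

Step 5
Reactants: 8 menthyl cyclooctatrienecarboxylate (with its diastereomer)
Product: 9 (−)-menthyl (1R,6R,7S,8R)-1,3,5,7,8-pentamethylbicyclo[4.2.0]octa-2,4-diene-7-carboxylate (cis-fused; ester endo under the diene; CH3 on C1, C7, C8 and H on C6 on the other face of ring B)
Conditions: toluene, 50 °C, dark, Ar; then chromatography on SiO2 and crystallisation
Reagents that add atoms: none
Why: Thermal disrotatory 6π electrocyclisation (cyclooctatriene to bicyclo[4.2.0]octadiene valence isomerisation); disrotation makes the fusion cis, and C1 and C6 are set relative to C7 and C8 by the sense of rotation, which puts either the ester or the two methyls under the diene. No strong bias is predicted, but all isomers (two antipodal carbocycles, each endo or exo) are diastereomers thanks to the menthyl group, so 9 can be separated.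

Step 6
Reactants: 9 menthyl bicyclooctadienecarboxylate
Product: 10 [(1R,6R,7S,8R)-1,3,5,7,8-pentamethylbicyclo[4.2.0]octa-2,4-dien-7-yl]methanol
Conditions: LiAlH4, Et2O, 0 °C → rt; then H2O, aq NaOH
Reagents that add atoms: none
Why: Hydride reduction of an ester to the primary alcohol; the diene is inert to LiAlH4 and no stereocentre is touched. The auxiliary leaves as (−)-menthol and can be recovered.

Step 7
Reactants: 10 bicyclic alcohol
Product: 11 (1R,6R,7S,8R)-1,3,5,7,8-pentamethylbicyclo[4.2.0]octa-2,4-diene-7-carbaldehyde
Conditions: Dess–Martin periodinane, pyridine, CH2Cl2, 0 °C → rt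
Reagents that add atoms: none
Why: Dess–Martin oxidation of a neopentyl primary alcohol; pyridine buffers the acetic acid so that the acid-labile diene is spared. C7 bears no hydrogen, so the aldehyde cannot epimerise.

Step 8
Reactants: 11 bicyclic aldehyde; 12 methyl 2-methyl-3-oxopentanoate
Product: 14 methyl 5-hydroxy-2,4-dimethyl-3-oxo-5-[(1R,6R,7S,8R)-1,3,5,7,8-pentamethylbicyclo[4.2.0]octa-2,4-dien-7-yl]pentanoate (mixture of epimers in the chain), via dilithium dienolate of the keto ester 13 (not isolated)
Conditions: 12, LiN(i-Pr)2 (LDA, 2.1 equiv), THF, −78 → 0 °C; then 11, −78 → −40 °C; aq NH4Cl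
Reagents that add atoms: none
Why: Aldol addition of a β-keto ester dianion, which reacts at its more basic γ-carbon; 11 cannot enolise, so only addition is open. The three new chain stereocentres are of no consequence, since all become sp2 in steps 9 and 10.

Step 9
Reactants: 14 aldol adduct
Product: 15 methyl 2,4-dimethyl-3,5-dioxo-5-[(1R,6R,7S,8R)-1,3,5,7,8-pentamethylbicyclo[4.2.0]octa-2,4-dien-7-yl]pentanoate
Conditions: Dess–Martin periodinane, pyridine, CH2Cl2, rt
Reagents that add atoms: none
Why: Dess–Martin oxidation of a β-hydroxy ketone to the 1,3-diketone under near-neutral conditions, which avoids retro-aldol cleavage of the crowded adduct.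

Step 10
Reactants: 15 diketo ester
Product: 16 4-hydroxy-3,5-dimethyl-6-[(1R,6R,7S,8R)-1,3,5,7,8-pentamethylbicyclo[4.2.0]octa-2,4-dien-7-yl]-2H-pyran-2-one
Conditions: 1,8-diazabicyclo[5.4.0]undec-7-ene (DBU), toluene, rt → 40 °C; cold aq citric acid
Reagents that add atoms: none
Why: Base-induced cyclisation of a 3,5-dioxo ester, in which the enolate oxygen of the C5 ketone attacks the ester (6-exo-trig), methoxide leaves and tautomerisation gives the 4-hydroxy-2-pyranone. The quaternary C7 allows enolisation only towards the chain, and the mild temperature leaves the ring fusion untouched.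

Step 11
Reactants: 16 hydroxypyranone
Product: 18 2-methoxy-3,5-dimethyl-6-[(1R,6R,7S,8R)-1,3,5,7,8-pentamethylbicyclo[4.2.0]octa-2,4-dien-7-yl]-4H-pyran-4-one, via hydroxypyrylium triflate 17 (not isolated)
Conditions: MeOTf (1.1 equiv), CH2Cl2, 0 °C → rt; then aq NaHCO3
Reagents that add atoms: methyl trifluoromethanesulfonate, COS(=O)(=O)C(F)(F)F
Why: A hard methylating agent alkylates the neutral 4-hydroxy-2-pyranone at the lactone carbonyl oxygen, the basic site remote from the mobile proton, and gives the 4-hydroxy-2-methoxypyrylium salt 17. Loss of the proton on basic work-up leaves the 2-methoxy-4-pyranone rather than its 4-methoxy-2-pyranone isomer.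

Step 12
Reactants: 18 diene pyranone
Product: 19 6-[(1R,2R,5S,6R,7S,8R)-2,5-epidioxy-1,3,5,7,8-pentamethylbicyclo[4.2.0]oct-3-en-7-yl]-2-methoxy-3,5-dimethyl-4H-pyran-4-one (target)
Conditions: O2, 5,10,15,20-tetraphenylporphyrin (cat.), visible light (cut-off below 450 nm), CH2Cl2, −20 °C; cold work-up, deactivated SiO2
Reagents that add atoms: dioxygen, O=O
Why: [4+2] cycloaddition of singlet oxygen to an s-cis cyclohexadiene; the electron-poor pyranone is inert. C2 and C5 are set by attack on the convex face (the side of C1–CH3 and C6–H), because the concave face is closed by ring B and the endo pyranone.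

## Compound list

1 | 4,6-dimethyl-2H-pyran-2-one | CC1=CC(=O)OC(C)=C1 | starting material
2 | trans head-to-tail [4+4] photodimer of 1 (centrosymmetric bis-lactone) | CC1=C[C@]2(C)OC(=O)[C@H]1[C@]3(C)OC(=O)[C@H]2C(C)=C3 | intermediate
3 | 1,3,5,7-tetramethylcyclooctatetraene | CC1=CC(C)=CC(C)=CC(C)=C1 | intermediate
4 | dipotassium 1,3,5,7-tetramethylcyclooctatetraenediide | C[C-]1[CH-]C(C)=CC(C)=CC(C)=C1.[K+].[K+] | intermediate
5 | iodomethane | CI | starting material
6 | (−)-menthyl chloroformate | CC(C)[C@@H]1CC[C@@H](C)C[C@H]1OC(=O)Cl | starting material
7 | potassium 1,3,5,7,8-pentamethylcyclooctatrienide (delocalised, mirror-symmetric) | C[C-]1C(C)C(C)=CC(C)=CC(C)=C1.[K+] | intermediate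
8 | (−)-menthyl (1R,8R)-1,3,5,7,8-pentamethylcycloocta-2,4,6-triene-1-carboxylate | CC(C)[C@@H]1CC[C@@H](C)C[C@H]1OC(=O)[C@@]2(C)[C@H](C)C(C)=CC(C)=CC(C)=C2 | intermediate
9 | (−)-menthyl (1R,6R,7S,8R)-1,3,5,7,8-pentamethylbicyclo[4.2.0]octa-2,4-diene-7-carboxylate | CC(C)[C@@H]1CC[C@@H](C)C[C@H]1OC(=O)[C@@]2(C)[C@H](C)[C@@]3(C)C=C(C)C=C(C)[C@@H]23 | intermediate
10 | [(1R,6R,7S,8R)-1,3,5,7,8-pentamethylbicyclo[4.2.0]octa-2,4-dien-7-yl]methanol | OC[C@@]1(C)[C@H](C)[C@@]2(C)C=C(C)C=C(C)[C@@H]12 | intermediate
11 | (1R,6R,7S,8R)-1,3,5,7,8-pentamethylbicyclo[4.2.0]octa-2,4-diene-7-carbaldehyde | O=C[C@@]1(C)[C@H](C)[C@@]2(C)C=C(C)C=C(C)[C@@H]12 | intermediate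
12 | methyl 2-methyl-3-oxopentanoate | CCC(=O)C(C)C(=O)OC | starting material
13 | dilithium dienolate (dianion) of 12 | CC=C([O-])C(C)=C([O-])OC.[Li+].[Li+] | intermediate
14 | methyl 5-hydroxy-2,4-dimethyl-3-oxo-5-(bicyclooctadienyl)pentanoate, chain epimers | COC(=O)C(C)C(=O)C(C)C(O)[C@@]1(C)[C@H](C)[C@@]2(C)C=C(C)C=C(C)[C@@H]12 | intermediate
15 | methyl 2,4-dimethyl-3,5-dioxo-5-(bicyclooctadienyl)pentanoate | COC(=O)C(C)C(=O)C(C)C(=O)[C@@]1(C)[C@H](C)[C@@]2(C)C=C(C)C=C(C)[C@@H]12 | intermediate
16 | 4-hydroxy-3,5-dimethyl-6-(bicyclooctadienyl)-2H-pyran-2-one | Cc1c(O)c(C)c(=O)oc1[C@@]2(C)[C@H](C)[C@@]3(C)C=C(C)C=C(C)[C@@H]23 | intermediate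
17 | 4-hydroxy-2-methoxy-3,5-dimethyl-6-(bicyclooctadienyl)pyrylium triflate | COc1[o+]c([C@@]2(C)[C@H](C)[C@@]3(C)C=C(C)C=C(C)[C@@H]23)c(C)c(O)c1C.[O-]S(=O)(=O)C(F)(F)F | intermediate
18 | 2-methoxy-3,5-dimethyl-6-[(1R,6R,7S,8R)-1,3,5,7,8-pentamethylbicyclo[4.2.0]octa-2,4-dien-7-yl]-4H-pyran-4-one | COc1oc([C@@]2(C)[C@H](C)[C@@]3(C)C=C(C)C=C(C)[C@@H]23)c(C)c(=O)c1C | intermediate
19 | 6-[(1R,2R,5S,6R,7S,8R)-2,5-epidioxy-1,3,5,7,8-pentamethylbicyclo[4.2.0]oct-3-en-7-yl]-2-methoxy-3,5-dimethyl-4H-pyran-4-one | COc1oc([C@@]2(C)[C@H](C)[C@@]3(C)[C@@H]4OO[C@@](C)(C=C4C)[C@@H]23)c(C)c(=O)c1C | target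

## Step count and least certain steps

Total step count: 12. Longest linear sequence: 12 steps (1 to 19). Compounds 5, 6 and 12 are bought.

**Step 4 (key step, the only one labelled as a new method).**
- The most likely failure is acylation at an internal position (C3 or C5) instead of the terminus. The termini are shielded by the neighbouring C8 centre and by the bulk of 6, and cyclooctatrienyl anions tend to be trapped kinetically at internal carbons.
- Second methylation may compete, since 7 need not be less nucleophilic than 4.
- Proton transfer between 7 and unreacted 4, and electron transfer to 5 or 6, would scramble the product mixture.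

Fallback, by known chemistry, sets out from 6 and returns at 8.
- Compound 6 acylates the ylide made from EtPPh3Br and NaN(SiMe3)2 (two equivalents of each) to give the stabilised ylide (−)-menthyl 2-(triphenyl-λ5-phosphanylidene)propanoate F1.
- Copper-catalysed carbomagnesiation of prop-2-yn-1-ol (MeMgBr, CuI cat., then I2) gives (Z)-3-iodo-2-methylprop-2-en-1-ol F2.
- MnO2 oxidises F2 to (Z)-3-iodo-2-methylprop-2-enal F3.
- Wittig reaction of F1 with F3 gives (−)-menthyl (2E,4Z)-5-iodo-2,4-dimethylpenta-2,4-dienoate F4.
- Stork–Zhao-type olefination of (E)-2-methylbut-2-enal (EtPPh3I, n-BuLi, I2, NaN(SiMe3)2) gives (2Z,4E)-2-iodo-4-methylhexa-2,4-diene F5.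
- t-BuLi and then Me3SnCl convert F5 into trimethyl[(2Z,4E)-4-methylhexa-2,4-dien-2-yl]stannane F6.
- Stille coupling of F4 and F6 (PdCl2(MeCN)2 cat., a divalent palladium precatalyst, DMF, rt, dark) gives (−)-menthyl (2E,4Z,6Z,8E)-2,4,6,8-tetramethyldeca-2,4,6,8-tetraenoate F7.
- F7 is not isolated, because it closes by conrotatory 8π electrocyclisation to 8. The product is again the pair of trans diastereomers, and the route continues with step 5.

**Step 5.**
- Poor torquoselectivity of the disrotatory closure is likely. The ester-endo mode crowds three cis methyls on ring B, while the other mode puts two methyls under the diene.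
- Separation of the two menthyl diastereomers may be incomplete, because the auxiliary is remote from the ring stereocentres.
- Re-heating the unwanted closure isomer would return it to the equilibrium, but at the price of possible 8π opening and loss of configuration.

Fallback, from 9 to 10. The endo pair (9 and its partner with the mirror-image carbocycle), which differs in shape from the exo pair, is reduced with LiAlH4 to scalemic 10. Acylation with camphanic chloride of the handedness that makes the wanted ester the less soluble diastereomer (Et3N, 4-(dimethylamino)pyridine cat.) gives the crystalline [(1R,6R,7S,8R)-1,3,5,7,8-pentamethylbicyclo[4.2.0]octa-2,4-dien-7-yl]methyl camphanate F8. F8 is purified by crystallisation and cleaved with K2CO3 in MeOH to enantiopure 10.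

**Step 8.** Slow addition of the bulky dianion to the neopentyl, endo-oriented aldehyde is likely, as is retro-aldol reversal on warming, and either would leave low conversion.

Fallback, from 11 to 15, builds the chain with smaller nucleophiles. EtMgBr adds to 11 to give 1-(bicyclooctadienyl)propan-1-ol F9. Dess–Martin oxidation gives 1-(bicyclooctadienyl)propan-1-one F10. The lithium enolate of F10 (LiN(SiMe3)2, toluene) is C-acylated with methyl 3-chloro-2-methyl-3-oxopropanoate to give 15 directly.

**Step 11.** The trisubstituted diene may be protonated by the strongly acidic hydroxypyrylium salt before work-up. Regiocontrol may also erode if some of the pyranone reacts as its anion.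

Fallback, from 16 to 18, uses O-methylation by a diazoalkane (Me3SiCHN2, toluene/MeOH, 0 °C). Proton transfer from the acidic hydroxyl precedes alkylation within an ion pair, so no strong acid accumulates. Both O-methyl regioisomers are then expected, and 18 is separated by chromatography. No new compound lies on the way (F0).

**Step 12.**
- Schenck ene reaction may compete at the allylic methyls.
- The pyranone may undergo secondary photochemistry under the lamp.
- The peroxide may rearrange during long irradiation or on work-up, either by isomerisation of the O–O bridge or by base-induced cleavage at C2–H.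

Fallback, from 18 to 19, delivers singlet oxygen in the dark from a chemical carrier. 1,4-Dimethyl-1,4-dihydro-1,4-epidioxynaphthalene F11 is made beforehand by cold photooxygenation of 1,4-dimethylnaphthalene. It releases singlet oxygen at 0–25 °C in CH2Cl2, so that neither 18 nor 19 is irradiated.

## Further compounds

F1 | step 4 | (−)-menthyl 2-(triphenyl-λ5-phosphanylidene)propanoate | CC(C)[C@@H]1CC[C@@H](C)C[C@H]1OC(=O)C(C)=P(c2ccccc2)(c3ccccc3)c4ccccc4
F2 | step 4 | (Z)-3-iodo-2-methylprop-2-en-1-ol | OC/C(C)=C\I
F3 | step 4 | (Z)-3-iodo-2-methylprop-2-enal | O=C/C(C)=C\I
F4 | step 4 | (−)-menthyl (2E,4Z)-5-iodo-2,4-dimethylpenta-2,4-dienoate | CC(C)[C@@H]1CC[C@@H](C)C[C@H]1OC(=O)/C(C)=C/C(C)=C\I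
F5 | step 4 | (2Z,4E)-2-iodo-4-methylhexa-2,4-diene | C/C=C(C)/C=C(C)\I
F6 | step 4 | trimethyl[(2Z,4E)-4-methylhexa-2,4-dien-2-yl]stannane | C/C=C(C)/C=C(C)\[Sn](C)(C)C
F7 | step 4 | (−)-menthyl (2E,4Z,6Z,8E)-2,4,6,8-tetramethyldeca-2,4,6,8-tetraenoate | CC(C)[C@@H]1CC[C@@H](C)C[C@H]1OC(=O)/C(C)=C/C(C)=C\C(C)=C/C(C)=C/C
F8 | step 5 | [(1R,6R,7S,8R)-1,3,5,7,8-pentamethylbicyclo[4.2.0]octa-2,4-dien-7-yl]methyl camphanate (hand of the camphanoyl group not drawn) | O=C(OC[C@@]1(C)[C@H](C)[C@@]2(C)C=C(C)C=C(C)[C@@H]12)C34CCC(C)(C(=O)O3)C4(C)C
F9 | step 8 | 1-[(1R,6R,7S,8R)-1,3,5,7,8-pentamethylbicyclo[4.2.0]octa-2,4-dien-7-yl]propan-1-ol (carbinol epimers) | CCC(O)[C@@]1(C)[C@H](C)[C@@]2(C)C=C(C)C=C(C)[C@@H]12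
F10 | step 8 | 1-[(1R,6R,7S,8R)-1,3,5,7,8-pentamethylbicyclo[4.2.0]octa-2,4-dien-7-yl]propan-1-one | CCC(=O)[C@@]1(C)[C@H](C)[C@@]2(C)C=C(C)C=C(C)[C@@H]12
F0 | step 11 | none | none
F11 | step 12 | 1,4-dimethyl-1,4-dihydro-1,4-epidioxynaphthalene | CC12C=CC(C)(OO1)c1ccccc12
A1 | alternative 1 | 2,4,6-trimethyl-4-[(E)-2-methylbut-2-enyloxy]cyclohexa-2,5-dien-1-one | C/C=C(C)/COC1(C)C=C(C)C(=O)C(C)=C1
A2 | alternative 1 | tricyclic photoadduct (cyclobutane fused to the trimethylcyclohexenone, C5–O–CH2–C7 ether bridge) | O1C[C@@]2(C)[C@H](C)[C@@]3(C)C(=O)C(C)=C[C@]1(C)[C@@H]23
A3 | alternative 2 | (2Z,6Z)-4-[(tert-butyldimethylsilyloxy)methyl]-2,4,5,6-tetramethyl-8-oxonona-2,6-dienal (C7 and C8 configured as in the target) | O=C/C(C)=C\[C@@](C)(CO[Si](C)(C)C(C)(C)C)[C@H](C)/C(C)=C\C(C)=O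
A4 | alternative 2 | 7-[(tert-butyldimethylsilyloxy)methyl]-1,3,5,7,8-pentamethylcycloocta-1,3,5-triene | CC(C)(C)[Si](C)(C)OC[C@@]1(C)[C@H](C)C(C)=CC(C)=CC(C)=C1
A5 | alternative 2 | 7-[(tert-butyldimethylsilyloxy)methyl]-1,3,5,7,8-pentamethylbicyclo[4.2.0]octa-2,4-diene | CC(C)(C)[Si](C)(C)OC[C@@]2(C)[C@H](C)[C@@]3(C)C=C(C)C=C(C)[C@@H]23
A6 | alternative 3 | (2Z)-2-ethylidene-4,6-dimethyl-6-[(1Z)-3-(tert-butyldimethylsilyloxy)-2-methylprop-1-enyl]-3,6-dihydro-2H-pyran (drawn for a chair-like transition state) | C/C=C1\O[C@](C)(/C=C(C)\CO[Si](C)(C)C(C)(C)C)C=C(C)C1
A7 | alternative 3 | 7-[(tert-butyldimethylsilyloxy)methyl]-3,5,7,8-tetramethylcycloocta-3,5-dien-1-one | CC(C)(C)[Si](C)(C)OC[C@@]1(C)[C@H](C)C(=O)CC(C)=CC(C)=C1
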